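## Analysis of the target

Methylarzanol (19) is made of two six-membered rings joined through one methylene carbon. One ring is a fully substituted 2-methoxy-4H-pyran-4-one: O1, C2 with the methoxy group, C3 with the bridge, the C4 carbonyl, C5 with methyl and C6 with ethyl. The other is a hexasubstituted benzene of the acylphloroglucinol type: C1′ carries the bridge, C2′, C4′ and C6′ carry hydroxyls, C3′ the prenyl group and C5′ the acetyl group. The molecule has no stereocentre, and the prenyl double bond has two identical methyl groups, so there is no stereochemical relationship to control.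

Four parts are sensitive:
- The 2-methoxy-4-pyranone is a vinylogous ortho ester that aqueous acid or hydroxide converts into the 4-hydroxy-2-pyranone.
- The prenyl group cyclises onto a neighbouring phenol under acid and does not survive hydrogenation.
- The phloroglucinol is alkylated at oxygen as well as carbon and can be dearomatised.
- The methylene bridge links two enol-type carbons and can be cleaved by acid.

The difficulty is therefore one of order and selectivity: three different substituents on the three arene carbons, methylation of the pyranone on the lactone oxygen and not on the 4-hydroxyl, and union of the rings through exactly one carbon. The route rests on one structural observation. C2, C3 and C4 of the pyranone with the bridging CH2 are an arylmethylmalonyl unit, and a phenol ortho to the bridge can hold the C2 carboxyl as the six-membered lactone of a dihydrocoumarin. In that form the future C4 can be an acid chloride and the future C2 is an activated aryl ester tied to the arene, so the pyranone can be assembled from the C5–C6–O1 unit of a ketone while the lactone opens and returns the phenol.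

## Retrosynthetic reasoning

**19 ⇒ 17 + 18.** The bond between arene carbon C3′ and the prenyl CH2 is cut first. The prenyl alkene would not survive the hydrogenation, the acid chloride formation or the electrophilic methylation used earlier, so it has to come last. In 17 only one arene carbon is unsubstituted, so the position of attack is not in question; the forward reaction has to favour carbon over oxygen alkylation of the phloroglucinol anion with 18.

**17 ⇒ 16.** Two phenols are returned to their acetates. Acetates are stable to acid chloride and ketene chemistry and to the methylating agent, and they leave by methanolysis, in which methoxide can only exchange the methoxy group at C2 for itself.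

**16 ⇒ 14.** The O–CH3 bond at the C2 oxygen is cut, which leads back to the 4-hydroxy-2-pyranone 14. The forward step must alkylate the neutral hydroxypyranone on its lactone carbonyl oxygen so that the 4-pyranone tautomer is fixed.

**14 ⇒ 9 + 11 (key disconnection).** The pyranone bonds C4–C5 and O1–C2 are cut. This separates the C5–C6–O1 unit with its methyl and ethyl groups as enol silane 11 and leaves C2–C3–C4 with the arylmethyl branch as the malonyl unit of 9. In 9, C4 is an acid chloride and C2 is the lactone carbonyl held by the phenol ortho to the bridge. Cutting here is preferred to cutting the bridge because the bridge carbon is then introduced at the aldehyde stage, where exactly one carbon is attached to the arene. The forward reaction has to acylate 11 at carbon, presumably through acylketene 12, and then let the enol oxygen of the resulting lactone 13 displace the aryl oxygen from the lactone carbonyl. One operation therefore builds the ring, joins the two halves and unmasks the phenol.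

**9 ⇒ 8 ⇒ 7.** The C–Cl bond goes back to acid 8, and the two hydrogens at C3 and C4 go back to the coumarin 7. Hydrogenation is placed here because no other reducible alkene is present yet.

**7 ⇒ 6 ⇒ 3 + 4.** After removal of the acetates, the C3=C4 double bond and the lactone C–O bond of 6 are cut together, a Knoevenagel condensation and lactonisation of aldehyde 3 with Meldrum's acid 4. This sets the bridge carbon and the complete malonyl unit in one step. The lactone is expected to close on the hydroxyl para to the acetyl group, which is the one not tied up by hydrogen bonding to the ketone; this places the acetyl at C6 of the chromene.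

**3 ⇒ 1 and 11 ⇒ 10.** The formyl carbon is removed from 3 to give phloracetophenone 1, which already holds the acetyl group and the three hydroxyls. Enol silane 11 comes from 3-pentanone 10 by silylation.

## Alternatives that were turned down

**Alternative 1:** The benzene ring is built instead of bought, by cutting the arene bonds C2′–C3′ and C4′–C5′ (Danheiser benzannulation).
- Forward key step: heating 4-[(6-ethyl-2-methoxy-5-methyl-4-oxo-4H-pyran-3-yl)methyl]-3-(triisopropylsilyloxy)cyclobut-2-en-1-one A2 opens it to a vinylketene. This adds the prenyl-substituted siloxyalkyne A3 by [2+2]; a second four-electron opening and a six-electron closure give the phenol A1.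
- For: every substituent is placed by construction and the prenyl group enters with the alkyne, so there is no C- versus O-prenylation. On this point the alternative is stronger than the chosen route.
- Against: A1 has hydrogen where the acetyl group belongs, between two bulky silyl ethers. A Friedel–Crafts acylation would be needed on a prenylated, acid-sensitive arene next to the methoxypyranone, followed by desilylation. A2 must carry the finished methoxypyranone on a cyclobutenone that is itself a multistep building block, A3 needs its own synthesis, and the cascade runs hot.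
- Comparison: the chosen route is shorter and uses an arene that already contains the acetyl group. It gives up constructive control of the prenyl position, but at that stage only one arene carbon is free.

**Alternative 2:** The pyranone bonds C3–C4 and O1–C2 are cut with the methoxy group already on C2.
- Forward key step: thermolysis of 6-ethyl-2,2,5-trimethyl-4H-1,3-dioxin-4-one A5 releases the acylketene A6. A6 reacts as a 1-oxadiene with the ketene dimethyl acetal A7, and loss of one methoxy group as the alcohol gives the methoxypyranone A4.
- For: the methoxy group is placed without any question of regiochemistry, which is stronger than the chosen route, where a selective methylation is needed. Cycloadditions of acylketenes with electron-rich alkenes are dependable.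
- Against: A4 is a tribenzyl ether with neither acetyl nor prenyl group. After hydrogenolysis, a symmetrical and very reactive phloroglucinol would have to be mono-acetylated at carbon under Lewis or Brønsted acid, with the methoxypyranone and the bridge present, and then prenylated. A7 is a moisture-sensitive monosubstituted ketene acetal.
- Comparison: the chosen route pays one methylation step but never exposes the methoxypyranone to Friedel–Crafts conditions.

**Alternative 3:** The aryl–O, aryl–C and bridge–C3 bonds are cut, the bridge carbon coming from N,N-dimethylformamide A11.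
- Forward key step: CsF releases the aryne from the silylaryl triflate A9. The aryne adds across the C=O bond of A11 by [2+2] and opens to an ortho-quinone methide, which is captured by C3 of the hydroxypyranone A10 to give A8.
- For: three components are joined in one flask under mild conditions, and A10 is available in one known step. In convergence the alternative is at least equal to the chosen route.
- Against: the bridge carbon arrives with a dimethylamino group that must be removed reductively. The arene lacks acetyl and prenyl groups, the pyranone still has to be methylated, and A9 needs several steps from phloroglucinol. The late C-acetylation has the problems described for alternative 2.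
- Comparison: the chosen route reaches the bridge at the right oxidation level after one hydrogenation and carries the acetyl group from the first step.

Key step: step 7

Assumption: the Knoevenagel lactonisation is taken to close on the hydroxyl para to the acetyl group, which is not chelated by the ketone, so the route is written for the 6-acetyl lactone series; closure on the other hydroxyl is treated among the uncertain steps.

## Route

**Step 1**
Reactants: 1 2,4,6-trihydroxyacetophenone
Product: 3 3-acetyl-2,4,6-trihydroxybenzaldehyde, via aryl iminium chloride 2 (not isolated)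
Conditions: POCl3 (1.1 equiv), DMF, EtOAc, 0 °C → rt; then H2O, 60 °C
Reagents that add atoms: N,N-dimethylformamide CN(C)C=O; water O
Why: Vilsmeier–Haack formylation of a highly activated arene; the two free ring carbons of 1 are equivalent and the first formyl group deactivates the ring towards a second. Warm water hydrolyses iminium 2 to the aldehyde.

**Step 2**
Reactants: 3 3-acetyl-2,4,6-trihydroxybenzaldehyde; 4 Meldrum's acid (2,2-dimethyl-1,3-dioxane-4,6-dione)
Product: 6 6-acetyl-5,7-dihydroxy-2-oxo-2H-chromene-3-carboxylic acid, via arylidene Meldrum's acid 5 (not isolated)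
Conditions: piperidinium acetate (10 mol %), EtOH, rt → 60 °C
Reagents that add atoms: none
Why: Knoevenagel condensation of a salicylaldehyde with Meldrum's acid, then attack of an ortho hydroxyl on the dioxanedione with loss of acetone, is the standard route to coumarin-3-carboxylic acids. Of the two ortho hydroxyls, the one para to the acetyl group is unhindered and not hydrogen-bonded to the ketone, as in O-functionalisation of acylphloroglucinols, so the 6-acetyl lactone is expected.

**Step 3**
Reactants: 6 6-acetyl-5,7-dihydroxy-2-oxo-2H-chromene-3-carboxylic acid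
Product: 7 6-acetyl-5,7-diacetoxy-2-oxo-2H-chromene-3-carboxylic acid
Conditions: Ac2O (4 equiv), pyridine, DMAP (cat.), 0 °C → rt; then H2O–THF, rt
Reagents that add atoms: acetic anhydride CC(=O)OC(C)=O
Why: Nucleophile-catalysed O-acetylation; DMAP overcomes the hydrogen bonding of the hydroxyls that flank the ketone. The mixed anhydride formed at the carboxyl group is hydrolysed in the aqueous stage.

**Step 4**
Reactants: 7 6-acetyl-5,7-diacetoxy-2-oxo-2H-chromene-3-carboxylic acid
Product: 8 6-acetyl-5,7-diacetoxy-2-oxochromane-3-carboxylic acid (racemic)
Conditions: H2 (1 atm), 10% Pd/C, EtOAc–THF, rt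
Reagents that add atoms: none
Why: Heterogeneous hydrogenation of the electron-poor conjugated C3=C4 bond of a coumarin-3-carboxylic acid is fast, whereas the aryl acetates, the lactone and the twisted aryl ketone should be inert. C3 becomes a stereocentre, formed racemic and of no consequence because it is sp2 again after step 7.

**Step 5**
Reactants: 8 6-acetyl-5,7-diacetoxy-2-oxochromane-3-carboxylic acid (racemic)
Product: 9 6-acetyl-5,7-diacetoxy-2-oxochromane-3-carbonyl chloride (racemic)
Conditions: (COCl)2 (1.5 equiv), DMF (cat.), CH2Cl2, 0 °C → rt; concentrated and used crude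
Reagents that add atoms: oxalyl chloride O=C(Cl)C(=O)Cl
Why: Acid chloride formation through the chloroiminium species under cold, non-basic conditions, which leave the esters and the ketone untouched. Using the chloride crude avoids hydrolysis and premature ketene formation.

**Step 6**
Reactants: 10 3-pentanone
Product: 11 (Z)-3-(trimethylsilyloxy)pent-2-ene
Conditions: TMSCl, NaI, Et3N, MeCN, rt
Reagents that add atoms: chlorotrimethylsilane C[Si](C)(C)Cl
Why: Silylation of the ketone with iodotrimethylsilane made in the flask under equilibrating conditions gives the silyl enol ether, mainly as the Z isomer. The geometry is not carried into the product.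

**Step 7**
Reactants: 9 6-acetyl-5,7-diacetoxy-2-oxochromane-3-carbonyl chloride (racemic); 11 (Z)-3-(trimethylsilyloxy)pent-2-ene
Product: 14 3-[(3-acetyl-2,4-diacetoxy-6-hydroxyphenyl)methyl]-6-ethyl-4-hydroxy-5-methyl-2H-pyran-2-one, via acylketene 12 (not isolated), via acylated lactone 13 (not isolated)
Conditions: 11 (2 equiv), i-Pr2NEt (1.2 equiv), CH2Cl2, –78 → 0 °C; then i-Pr2NEt (2 equiv), rt → 40 °C; 1 M HCl work-up
Reagents that add atoms: none
Why: Proposed new method: i-Pr2NEt removes the doubly activated C3–H of 9 and chloride leaves, giving the disubstituted acylketene 12, whose carbonyl carbon is attacked by the nucleophilic carbon of 11 with transfer of silicon to oxygen, so that C4–C5 is formed and lactone 13 results as its enol or silyl enol. With the excess amine the 1,3-diketone of 13 enolises towards the ethyl ketone, and this enol oxygen adds to the lactone carbonyl in a 6-exo-trig addition–elimination that forms O1–C2 and expels the aryl oxide, a phenoxide para to an acetyl group and so a good leaving group. The pyran-2,4-dione formed tautomerises to the 4-hydroxy-2-pyranone, which is deprotonated under the conditions, and this should make the ring transfer irreversible. The closest known reaction type is the synthesis of 4-hydroxy-2-pyranones from malonyl dichlorides, (chlorocarbonyl)ketenes or activated aryl malonates and ketone enol derivatives; what is new is that the second acyl donor is an aryl lactone that opens as the pyranone closes. Carbon acylation is expected because ketenes and acid chlorides attack silyl enol ethers at carbon, and only the lactone carbonyl is within six-membered reach of the enol oxygen, since attack on either aryl acetate would need a ring of ten or more atoms. No stereocentre results: C3 of 9 and the two centres of 13 all become sp2 in 14, so neither the racemic nature of 9 nor the geometry of 11 matters. A [2+2] or hetero-[4+2] adduct of 12 and 11, should one form in place of the open adduct, contains the same C4–C5 bond and is expected to funnel into the same pyranone skeleton once silicon is lost.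

**Step 8**
Reactants: 14 3-[(3-acetyl-2,4-diacetoxy-6-hydroxyphenyl)methyl]-6-ethyl-4-hydroxy-5-methyl-2H-pyran-2-one
Product: 16 3-[(3-acetyl-2,4-diacetoxy-6-hydroxyphenyl)methyl]-6-ethyl-2-methoxy-5-methyl-4H-pyran-4-one, via methoxypyrylium triflate 15 (not isolated)
Conditions: MeOTf (1.3 equiv), CH2Cl2, 0 °C → rt; then aq. NaHCO3
Reagents that add atoms: methyl trifluoromethanesulfonate COS(=O)(=O)C(F)(F)F
Why: Neutral 4-hydroxy-2-pyranones are alkylated by hard methylating agents at the lactone carbonyl oxygen, their most nucleophilic site, giving a 4-hydroxy-2-methoxypyrylium salt that loses a proton to the 2-methoxy-4-pyranone. No base is present, so the free phenol should not be methylated, and the acetates and the ketone are inert.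

**Step 9**
Reactants: 16 3-[(3-acetyl-2,4-diacetoxy-6-hydroxyphenyl)methyl]-6-ethyl-2-methoxy-5-methyl-4H-pyran-4-one
Product: 17 3-[(3-acetyl-2,4,6-trihydroxyphenyl)methyl]-6-ethyl-2-methoxy-5-methyl-4H-pyran-4-one
Conditions: K2CO3 (2.2 equiv), MeOH, 0 °C; then aq. NaH2PO4
Reagents that add atoms: none
Why: Transesterification of aryl acetates by methoxide is fast at 0 °C. Attack of methoxide at C2 of the pyranone only exchanges methoxy for methoxy, and the absence of water and the low temperature protect the pyranone from hydrolysis.

**Step 10**
Reactants: 17 3-[(3-acetyl-2,4,6-trihydroxyphenyl)methyl]-6-ethyl-2-methoxy-5-methyl-4H-pyran-4-one; 18 prenyl bromide (1-bromo-3-methylbut-2-ene)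
Product: 19 methylarzanol, 3-{[3-acetyl-2,4,6-trihydroxy-5-(3-methylbut-2-en-1-yl)phenyl]methyl}-6-ethyl-2-methoxy-5-methyl-4H-pyran-4-one
Conditions: NaOMe (1.1 equiv), 18 (1.5 equiv, in portions), MeOH, 0 °C; then aq. NaH2PO4
Reagents that add atoms: none
Why: C-alkylation of an acylphloroglucinol monoanion by an allylic bromide in a protic solvent, which hydrogen-bonds the oxygens and directs the electrophile to carbon. Only one ring carbon is unsubstituted, and methanol as solvent keeps a methoxy group on C2 of the pyranone.

## Compound list

1 | 2,4,6-trihydroxyacetophenone | CC(=O)c1c(O)cc(O)cc1O | starting material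
2 | N-[(3-acetyl-2,4,6-trihydroxyphenyl)methylidene]-N-methylmethanaminium chloride | CC(=O)c1c(O)cc(O)c(C=[N+](C)C)c1O.[Cl-] | intermediate (not isolated)
3 | 3-acetyl-2,4,6-trihydroxybenzaldehyde | CC(=O)c1c(O)cc(O)c(C=O)c1O | intermediate
4 | Meldrum's acid (2,2-dimethyl-1,3-dioxane-4,6-dione) | CC1(C)OC(=O)CC(=O)O1 | starting material
5 | 5-[(3-acetyl-2,4,6-trihydroxyphenyl)methylidene]-2,2-dimethyl-1,3-dioxane-4,6-dione | CC(=O)c1c(O)cc(O)c(C=C2C(=O)OC(C)(C)OC2=O)c1O | intermediate (not isolated)
6 | 6-acetyl-5,7-dihydroxy-2-oxo-2H-chromene-3-carboxylic acid | CC(=O)c1c(O)cc2oc(=O)c(C(=O)O)cc2c1O | intermediate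
7 | 6-acetyl-5,7-diacetoxy-2-oxo-2H-chromene-3-carboxylic acid | CC(=O)Oc1cc2oc(=O)c(C(=O)O)cc2c(OC(C)=O)c1C(C)=O | intermediate
8 | 6-acetyl-5,7-diacetoxy-2-oxochromane-3-carboxylic acid (racemic) | CC(=O)Oc1cc2OC(=O)C(C(=O)O)Cc2c(OC(C)=O)c1C(C)=O | intermediate
9 | 6-acetyl-5,7-diacetoxy-2-oxochromane-3-carbonyl chloride (racemic) | CC(=O)Oc1cc2OC(=O)C(C(=O)Cl)Cc2c(OC(C)=O)c1C(C)=O | intermediate
10 | 3-pentanone | CCC(=O)CC | starting material
11 | (Z)-3-(trimethylsilyloxy)pent-2-ene | C/C=C(\O[Si](C)(C)C)CC | intermediate
12 | 6-acetyl-5,7-diacetoxy-3-(oxomethylidene)chroman-2-one | CC(=O)Oc1cc2OC(=O)C(=C=O)Cc2c(OC(C)=O)c1C(C)=O | intermediate (not isolated)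
13 | 6-acetyl-5,7-diacetoxy-3-(2-methyl-3-oxopentanoyl)chroman-2-one (mixture of diastereomers and enol tautomers) | CCC(=O)C(C)C(=O)C1Cc2c(OC(C)=O)c(C(C)=O)c(OC(C)=O)cc2OC1=O | intermediate (not isolated)
14 | 3-[(3-acetyl-2,4-diacetoxy-6-hydroxyphenyl)methyl]-6-ethyl-4-hydroxy-5-methyl-2H-pyran-2-one | CCc1oc(=O)c(Cc2c(O)cc(OC(C)=O)c(C(C)=O)c2OC(C)=O)c(O)c1C | intermediate
15 | 3-[(3-acetyl-2,4-diacetoxy-6-hydroxyphenyl)methyl]-6-ethyl-4-hydroxy-2-methoxy-5-methylpyrylium trifluoromethanesulfonate | CCc1[o+]c(OC)c(Cc2c(O)cc(OC(C)=O)c(C(C)=O)c2OC(C)=O)c(O)c1C.[O-]S(=O)(=O)C(F)(F)F | intermediate (not isolated)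
16 | 3-[(3-acetyl-2,4-diacetoxy-6-hydroxyphenyl)methyl]-6-ethyl-2-methoxy-5-methyl-4H-pyran-4-one | CCc1oc(OC)c(Cc2c(O)cc(OC(C)=O)c(C(C)=O)c2OC(C)=O)c(=O)c1C | intermediate
17 | 3-[(3-acetyl-2,4,6-trihydroxyphenyl)methyl]-6-ethyl-2-methoxy-5-methyl-4H-pyran-4-one | CCc1oc(OC)c(Cc2c(O)cc(O)c(C(C)=O)c2O)c(=O)c1C | intermediate
18 | prenyl bromide (1-bromo-3-methylbut-2-ene) | CC(C)=CCBr | starting material
19 | methylarzanol | CCc1oc(OC)c(Cc2c(O)c(CC=C(C)C)c(O)c(C(C)=O)c2O)c(=O)c1C | target

## Step count and uncertain steps

Total step count: 10. Longest linear sequence: 9 steps (1 → 19 through steps 1–5 and 7–10); step 6 is a one-step branch.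

**Step 7 (key step).** Several things may go wrong:
- The ketene may dimerise or oligomerise before the enol silane captures it.
- The acylated lactone may fail to isomerise under mild amine, because the hindered diketone enol does not reach the lactone carbonyl or the equilibrium is slow.
- The released phenoxide may take an acetyl group from an aryl acetate of another molecule.
- The ring may close through the lactone oxygen instead of the ketone oxygen, which would leave the aryl oxygen on C2 of a 4-pyranone. Methoxide in step 9 should exchange that aryl oxygen for methoxy, so this last deviation is tolerable.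

The fallback uses known chemistry and separates pyranone formation from the joining of the rings; it sets out from 11 and 1 and returns at 17. Enol silane 11 and malonyl dichloride (Et2O, –78 °C → rt) give 6-ethyl-4-hydroxy-5-methyl-2H-pyran-2-one F1 by the established acylation–lactonisation of silyl enol ethers. F1 is aminomethylated at C3 with Eschenmoser's salt (Me2N=CH2+ I−) to 3-[(dimethylamino)methyl]-6-ethyl-4-hydroxy-5-methyl-2H-pyran-2-one F2. On warming, F2 loses dimethylamine to give 6-ethyl-5-methyl-3-methylidene-2H-pyran-2,4(3H)-dione F3. F3 is trapped in the same flask by an excess of 1 in a Friedel–Crafts-type conjugate addition, giving 3-[(3-acetyl-2,4,6-trihydroxyphenyl)methyl]-6-ethyl-4-hydroxy-5-methyl-2H-pyran-2-one F4. Methylation of F4 with MeOTf as in step 8 then gives 17.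

**Step 8.** Methylation may occur at the 4-oxygen instead of the lactone carbonyl oxygen. The free phenol next to the bridge may also add to C2 of the methoxypyrylium intermediate with loss of methanol; the methoxide of step 9 should reverse that. The fallback blocks both hydroxyls first; it sets out from 14 and returns at 17. Silylation of 14 (TBSCl, imidazole, DMF) gives 3-{[3-acetyl-2,4-diacetoxy-6-(tert-butyldimethylsilyloxy)phenyl]methyl}-4-(tert-butyldimethylsilyloxy)-6-ethyl-5-methyl-2H-pyran-2-one F5. In F5, MeOTf can reach only the lactone carbonyl oxygen. Loss of silicon from the 4-oxygen of the pyrylium ion gives 3-{[3-acetyl-2,4-diacetoxy-6-(tert-butyldimethylsilyloxy)phenyl]methyl}-6-ethyl-2-methoxy-5-methyl-4H-pyran-4-one F6. K2CO3 in MeOH then cleaves the aryl silyl ether together with the acetates and gives 17.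

**Step 10.** Alkylation at oxygen, a second or dearomatising alkylation at substituted ring carbons, and solvolysis of the bromide by methanol may all lower the yield. The fallback replaces the phenoxide alkylation by an allylic substitution under neutral conditions; it sets out from 17 and returns at 19. Compound 17 is treated with tert-butyl 3-methylbut-2-en-1-yl carbonate and Pd(PPh3)4 (zerovalent palladium, 5 mol %) in THF at rt (Tsuji–Trost reaction). The prenyl–palladium intermediate is attacked at its unsubstituted terminus, and any O-prenyl ether formed first is re-ionised by the catalyst, so the C-prenyl product should accumulate. This fallback makes no new compound (F0).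

**Step 2.** The lactone may close partly or mainly on the hydroxyl next to the acetyl group. The fallback does not rely on the selectivity and erases the regiochemistry later; it sets out from 3 and 4 and returns at 17. The isomeric 8-acetyl-5,7-dihydroxy-2-oxo-2H-chromene-3-carboxylic acid F7 is carried on alone or mixed with 6. It is acetylated to 8-acetyl-5,7-diacetoxy-2-oxo-2H-chromene-3-carboxylic acid F8 and hydrogenated to 8-acetyl-5,7-diacetoxy-2-oxochromane-3-carboxylic acid F9. F9 is converted into 8-acetyl-5,7-diacetoxy-2-oxochromane-3-carbonyl chloride F10. With 11 under the conditions of step 7, F10 gives 3-[(3-acetyl-4,6-diacetoxy-2-hydroxyphenyl)methyl]-6-ethyl-4-hydroxy-5-methyl-2H-pyran-2-one F11. F11 is methylated to 3-[(3-acetyl-4,6-diacetoxy-2-hydroxyphenyl)methyl]-6-ethyl-2-methoxy-5-methyl-4H-pyran-4-one F12. Methanolysis of F12 as in step 9 gives the same triol 17 as 16 does, because the two series differ only in which phenols carry the acetates.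

## Further compounds

F1 | step 7 | 6-ethyl-4-hydroxy-5-methyl-2H-pyran-2-one | CCc1oc(=O)cc(O)c1C
F2 | step 7 | 3-[(dimethylamino)methyl]-6-ethyl-4-hydroxy-5-methyl-2H-pyran-2-one | CCc1oc(=O)c(CN(C)C)c(O)c1C
F3 | step 7 | 6-ethyl-5-methyl-3-methylidene-2H-pyran-2,4(3H)-dione | CCC1=C(C)C(=O)C(=C)C(=O)O1
F4 | step 7 | 3-[(3-acetyl-2,4,6-trihydroxyphenyl)methyl]-6-ethyl-4-hydroxy-5-methyl-2H-pyran-2-one | CCc1oc(=O)c(Cc2c(O)cc(O)c(C(C)=O)c2O)c(O)c1C
F5 | step 8 | 3-{[3-acetyl-2,4-diacetoxy-6-(tert-butyldimethylsilyloxy)phenyl]methyl}-4-(tert-butyldimethylsilyloxy)-6-ethyl-5-methyl-2H-pyran-2-one | CCc1oc(=O)c(Cc2c(O[Si](C)(C)C(C)(C)C)cc(OC(C)=O)c(C(C)=O)c2OC(C)=O)c(O[Si](C)(C)C(C)(C)C)c1C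
F6 | step 8 | 3-{[3-acetyl-2,4-diacetoxy-6-(tert-butyldimethylsilyloxy)phenyl]methyl}-6-ethyl-2-methoxy-5-methyl-4H-pyran-4-one | CCc1oc(OC)c(Cc2c(O[Si](C)(C)C(C)(C)C)cc(OC(C)=O)c(C(C)=O)c2OC(C)=O)c(=O)c1C
F0 | step 10 | none | none
F7 | step 2 | 8-acetyl-5,7-dihydroxy-2-oxo-2H-chromene-3-carboxylic acid | CC(=O)c1c(O)cc(O)c2cc(C(=O)O)c(=O)oc12
F8 | step 2 | 8-acetyl-5,7-diacetoxy-2-oxo-2H-chromene-3-carboxylic acid | CC(=O)c1c(OC(C)=O)cc(OC(C)=O)c2cc(C(=O)O)c(=O)oc12
F9 | step 2 | 8-acetyl-5,7-diacetoxy-2-oxochromane-3-carboxylic acid (racemic) | CC(=O)c1c(OC(C)=O)cc(OC(C)=O)c2c1OC(=O)C(C(=O)O)C2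
F10 | step 2 | 8-acetyl-5,7-diacetoxy-2-oxochromane-3-carbonyl chloride (racemic) | CC(=O)c1c(OC(C)=O)cc(OC(C)=O)c2c1OC(=O)C(C(=O)Cl)C2
F11 | step 2 | 3-[(3-acetyl-4,6-diacetoxy-2-hydroxyphenyl)methyl]-6-ethyl-4-hydroxy-5-methyl-2H-pyran-2-one | CCc1oc(=O)c(Cc2c(OC(C)=O)cc(OC(C)=O)c(C(C)=O)c2O)c(O)c1C
F12 | step 2 | 3-[(3-acetyl-4,6-diacetoxy-2-hydroxyphenyl)methyl]-6-ethyl-2-methoxy-5-methyl-4H-pyran-4-one | CCc1oc(OC)c(Cc2c(OC(C)=O)cc(OC(C)=O)c(C(C)=O)c2O)c(=O)c1C
A1 | alternative 1 | 6-ethyl-3-{[2-hydroxy-3-(3-methylbut-2-en-1-yl)-4,6-bis(triisopropylsilyloxy)phenyl]methyl}-2-methoxy-5-methyl-4H-pyran-4-one | CCc1oc(OC)c(Cc2c(O)c(CC=C(C)C)c(O[Si](C(C)C)(C(C)C)C(C)C)cc2O[Si](C(C)C)(C(C)C)C(C)C)c(=O)c1C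
A2 | alternative 1 | 4-[(6-ethyl-2-methoxy-5-methyl-4-oxo-4H-pyran-3-yl)methyl]-3-(triisopropylsilyloxy)cyclobut-2-en-1-one (racemic) | O=C1C=C(O[Si](C(C)C)(C(C)C)C(C)C)C1Cc1c(OC)oc(CC)c(C)c1=O
A3 | alternative 1 | triisopropyl[(5-methylhex-4-en-1-yn-1-yl)oxy]silane | CC(C)=CCC#CO[Si](C(C)C)(C(C)C)C(C)C
A4 | alternative 2 | 6-ethyl-2-methoxy-5-methyl-3-{[2,4,6-tris(benzyloxy)phenyl]methyl}-4H-pyran-4-one | CCc1oc(OC)c(Cc2c(OCc3ccccc3)cc(OCc3ccccc3)cc2OCc2ccccc2)c(=O)c1C
A5 | alternative 2 | 6-ethyl-2,2,5-trimethyl-4H-1,3-dioxin-4-one | CCC1=C(C)C(=O)OC(C)(C)O1
A6 | alternative 2 | 2-methylpent-1-ene-1,3-dione | CCC(=O)C(C)=C=O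
A7 | alternative 2 | 1,3,5-tris(benzyloxy)-2-(3,3-dimethoxyprop-2-en-1-yl)benzene | COC(OC)=CCc1c(OCc2ccccc2)cc(OCc2ccccc2)cc1OCc1ccccc1
A8 | alternative 3 | 3-{[2,4-bis(benzyloxy)-6-hydroxyphenyl](dimethylamino)methyl}-6-ethyl-4-hydroxy-5-methyl-2H-pyran-2-one (racemic) | CCc1oc(=O)c(C(N(C)C)c2c(O)cc(OCc3ccccc3)cc2OCc2ccccc2)c(O)c1C
A9 | alternative 3 | 3,5-bis(benzyloxy)-2-(trimethylsilyl)phenyl trifluoromethanesulfonate | C[Si](C)(C)c1c(OCc2ccccc2)cc(OCc2ccccc2)cc1OS(=O)(=O)C(F)(F)F
A10 | alternative 3 | 6-ethyl-4-hydroxy-5-methyl-2H-pyran-2-one | CCc1oc(=O)cc(O)c1C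
A11 | alternative 3 | N,N-dimethylformamide | CN(C)C=O
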